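**Retrosynthetic overview** (target numbering: C1 = CO2H … C17 = CH attached to the oxazole)
- Target ⇒ global desilylation of its tris-TBS ether; the C13–C14 bond is cut (Suzuki) into a vinyl iodide and an oxazolyl-dienyl boronate, so the basic oxazole never meets the silylium catalysts.
- C6–C7 ⇒ ε-selective, anti-selective bisvinylogous Mukaiyama aldol (new) between a C7 aldehyde and the bis-silyl trienediolate of 2-methylhepta-2,4-dienoic acid.
- C8–C9 and C10–C11 ⇒ two iterative IDPi-catalysed aldolisations (acetaldehyde enol silane, then (Z)-propanal enol silane) back to (E)-3-iodo-2-methylacrolein; the syn aldol sets the first stereocentres (C10, C11).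
- No ring is formed: the oxazole is bought as 2-methyloxazole-4-carbaldehyde.

Assumption: 5, 8, 18, 19 and 21 are catalogue chemicals; "IDPi" is a BINOL-derived imidodiphosphorimidate Brønsted acid whose enantiomer and 3,3′-aryl groups are fixed by screening for each of steps 4, 5 and 8.

**Step 1**
Reactants: 1 prop-2-yn-1-ol
Product: 3 (E)-3-iodo-2-methylprop-2-en-1-ol, via alkenylalane 2 (not isolated)
Conditions: AlMe3 (3 equiv), Cp2ZrCl2 (25 mol%), CH2Cl2, 0 °C → rt; then I2, THF, −30 → 0 °C; aq K2CO3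
Reagents that add atoms: trimethylaluminium C[Al](C)C; iodine II
Why: Zr-catalysed syn-carboalumination of the alkyne (Negishi) puts Me and Al cis with Al on the terminal carbon, and iododealumination with retention gives the E-iodoalkene.

**Step 2**
Reactants: 3 (E)-3-iodo-2-methylprop-2-en-1-ol
Product: 4 (E)-3-iodo-2-methylprop-2-enal
Conditions: MnO2 (15 equiv), CH2Cl2, rt, dark
Reagents that add atoms: none
Why: Allylic oxidation with MnO2 stops at the enal and leaves the C–I bond and the alkene geometry untouched.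

**Step 3**
Reactants: 5 allyloxy(tert-butyl)dimethylsilane
Product: 6 (Z)-tert-butyldimethyl(prop-1-en-1-yloxy)silane
Conditions: NiCl2(dppb) (2 mol%), LiBHEt3 (2 mol%), THF, rt; distil
Reagents that add atoms: none
Why: Nickel-hydride double-bond migration (hydrometalation/β-hydride elimination) of allyl silyl ethers is kinetically Z-selective through O–Ni coordination and gives the (Z)-enol silane.

**Step 4**
Reactants: 4 (E)-3-iodo-2-methylprop-2-enal; 6 (Z)-tert-butyldimethyl(prop-1-en-1-yloxy)silane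
Product: 7 (2R,3R,4E)-3-[(tert-butyldimethylsilyl)oxy]-5-iodo-2,4-dimethylpent-4-enal
Conditions: IDPi-A (1 mol%), 6 (1.3 equiv), toluene, −78 °C; Et3N quench
Reagents that add atoms: none
Why: Catalytic asymmetric Mukaiyama aldol of an aldehyde-derived enol silane under silylium–IDPi ion-pair catalysis: the chiral anion steers the (Z)-enol silane to the Re face of O-silylated 4 in an open syn-selective transition state (sets C11 R and the syn C10 methyl, the first stereocentres), the silyl group ends on the aldolate oxygen, and the confined pocket rejects the bulkier product so only one aldolisation occurs.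

**Step 5**
Reactants: 7 (2R,3R,4E)-3-[(tert-butyldimethylsilyl)oxy]-5-iodo-2,4-dimethylpent-4-enal; 8 tert-butyldimethyl(vinyloxy)silane
Product: 9 (3S,4S,5R,6E)-3,5-bis[(tert-butyldimethylsilyl)oxy]-7-iodo-4,6-dimethylhept-6-enal
Conditions: IDPi-B (more open pocket, 2–3 mol%), 8 (1.5 equiv), toluene, −60 °C; Et3N quench
Reagents that add atoms: none
Why: Second catalyst-controlled Mukaiyama single aldolisation (acetaldehyde enol silane): Si-face attack on 7 sets C9 anti to the α-methyl and 1,3-anti to the β-silyloxy group, the sense a very small enol silane also prefers intrinsically for a syn-α-methyl-β-oxy aldehyde, and silyl transfer gives the protected aldehyde directly.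

**Step 6**
Reactants: 10 (E)-pent-2-enal; 11 methylmalonic acid
Product: 13 (2E,4E)-2-methylhepta-2,4-dienoic acid, via hydroxy diacid 12 (not isolated)
Conditions: pyridine, piperidine (10 mol%), 90 °C; aq HCl
Reagents that add atoms: none
Why: Doebner–Knoevenagel condensation: aldol addition followed by anti decarboxylative dehydration gives the E-trisubstituted dienoic acid.

**Step 7**
Reactants: 13 (2E,4E)-2-methylhepta-2,4-dienoic acid
Product: 15 (3E,5E)-1,1-bis[(tert-butyldimethylsilyl)oxy]-2-methylhepta-1,3,5-triene, via dilithium trienediolate 14 (not isolated)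
Conditions: LDA (2.2 equiv), THF/DMPU, −78 → 0 °C; TBSCl (2.3 equiv), −78 °C → rt; pentane, filter, used crude
Reagents that add atoms: tert-butyldimethylsilyl chloride CC(C)(C)[Si](C)(C)Cl
Why: Double deprotonation (CO2H, then the ε-CH2) gives the extended dienediolate-type dianion, which is O,O-silylated in the presence of DMPU; the symmetric acetal terminus removes ketene-acetal E/Z isomerism and the extended 3E,5E geometry is favoured.

**Step 8**
Reactants: 9 (3S,4S,5R,6E)-3,5-bis[(tert-butyldimethylsilyl)oxy]-7-iodo-4,6-dimethylhept-6-enal; 15 (3E,5E)-1,1-bis[(tert-butyldimethylsilyl)oxy]-2-methylhepta-1,3,5-triene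
Product: 17 (2E,4E,6S,7R,9S,10S,11R,12E)-7,9,11-tris[(tert-butyldimethylsilyl)oxy]-13-iodo-2,6,10,12-tetramethyltrideca-2,4,12-trienoic acid, via silyl ester 16 (not isolated)
Conditions: IDPi-C (3 mol%), 15 (1.5 equiv), toluene, −78 → −50 °C; then THF/H2O/AcOH (8:2:1), 0 °C
Reagents that add atoms: none
Why: Proposed new method: an IDPi-catalysed, ε- and anti-selective bisvinylogous Mukaiyama aldol of an ε-methyl bis-silyl trienediolate, in which the silylium–IDPi ion pair O-silylates aldehyde 9 and the (5E)-trienolate attacks through its remote ε-carbon (largest HOMO coefficient, α-carbon blocked by its methyl group, γ-attack disfavoured inside the confined anion) in an open antiperiplanar transition state that puts the ε-methyl anti to the new carbinol and delivers it to the Si face (C7 R, C6 S; the weak 1,3-anti bias of the β-silyloxy group is overridden by the catalyst), the diene relaxing to 2E,4E and silyl transfer closing the cycle before mild hydrolysis of the silyl ester frees the acid; the closest known reaction types are the disulfonimide-catalysed ε-selective bisvinylogous Mukaiyama aldol of unsubstituted sorbate-derived trienolates and the anti-selective vinylogous Mukaiyama aldol of (E)-γ-methyl dienolates.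

**Step 9**
Reactants: 18 2-methyl-1,3-oxazole-4-carbaldehyde; 19 2-(triphenyl-λ5-phosphanylidene)propanal
Product: 20 (E)-2-methyl-3-(2-methyl-1,3-oxazol-4-yl)prop-2-enal
Conditions: toluene, 90 °C
Reagents that add atoms: none
Why: Wittig reaction of a stabilised formyl ylide is E-selective and the less electrophilic enal product does not react further.

**Step 10**
Reactants: 20 (E)-2-methyl-3-(2-methyl-1,3-oxazol-4-yl)prop-2-enal; 21 2-(dichloromethyl)-4,4,5,5-tetramethyl-1,3,2-dioxaborolane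
Product: 22 2-methyl-4-[(1E,3E)-2-methyl-4-(4,4,5,5-tetramethyl-1,3,2-dioxaborolan-2-yl)buta-1,3-dien-1-yl]-1,3-oxazole
Conditions: CrCl2 (8 equiv), LiI (4 equiv), THF, rt, dark
Reagents that add atoms: none
Why: Takai–Utimoto olefination (boron variant): the gem-dichromium species adds to the aldehyde and anti-periplanar elimination gives the E-alkenyl boronate.

**Step 11**
Reactants: 17 (2E,4E,6S,7R,9S,10S,11R,12E)-7,9,11-tris[(tert-butyldimethylsilyl)oxy]-13-iodo-2,6,10,12-tetramethyltrideca-2,4,12-trienoic acid; 22 2-methyl-4-[(1E,3E)-2-methyl-4-(4,4,5,5-tetramethyl-1,3,2-dioxaborolan-2-yl)buta-1,3-dien-1-yl]-1,3-oxazole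
Product: 23 (2E,4E,6S,7R,9S,10S,11R,12E,14E,16E)-7,9,11-tris[(tert-butyldimethylsilyl)oxy]-2,6,10,12,16-pentamethyl-17-(2-methyl-1,3-oxazol-4-yl)heptadeca-2,4,12,14,16-pentaenoic acid
Conditions: Pd(dppf)Cl2·CH2Cl2 (10 mol%), aq K3PO4 (4 equiv), degassed DMF, rt, dark; pH 4 work-up
Reagents that add atoms: none
Why: Suzuki–Miyaura coupling joins the two sp2 carbons with retention of both alkene geometries, and the carboxylate form of the acid protects C6 against base-induced deconjugation.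

**Step 12**
Reactants: 23 (2E,4E,6S,7R,9S,10S,11R,12E,14E,16E)-7,9,11-tris[(tert-butyldimethylsilyl)oxy]-2,6,10,12,16-pentamethyl-17-(2-methyl-1,3-oxazol-4-yl)heptadeca-2,4,12,14,16-pentaenoic acid
Product: 24 (2E,4E,6S,7R,9S,10S,11R,12E,14E,16E)-7,9,11-trihydroxy-2,6,10,12,16-pentamethyl-17-(2-methyl-1,3-oxazol-4-yl)heptadeca-2,4,12,14,16-pentaenoic acid (CNP0108844.1)
Conditions: HF·pyridine, excess pyridine, THF, 0 °C → rt, dark; pH 5 buffer
Reagents that add atoms: none
Why: Fluoride-driven cleavage of the three silyl ethers (Si–F bond formation), buffered with pyridine so the trienyl-allylic C11 alcohol does not ionise; no stereocentre is touched.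

**Compound list**
1 | prop-2-yn-1-ol | C#CCO | starting material
2 | dimethylaluminium (E)-3-(dimethylalumanyl)-2-methylprop-2-en-1-olate (alkenylalane) | C[Al](C)OC/C(C)=C/[Al](C)C | intermediate (not isolated)
3 | (E)-3-iodo-2-methylprop-2-en-1-ol | OC/C(C)=C/I | intermediate
4 | (E)-3-iodo-2-methylprop-2-enal | O=C/C(C)=C/I | intermediate
5 | allyloxy(tert-butyl)dimethylsilane | C=CCO[Si](C)(C)C(C)(C)C | starting material
6 | (Z)-tert-butyldimethyl(prop-1-en-1-yloxy)silane | C/C=C\O[Si](C)(C)C(C)(C)C | intermediate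
7 | (2R,3R,4E)-3-[(tert-butyldimethylsilyl)oxy]-5-iodo-2,4-dimethylpent-4-enal | I/C=C(\C)[C@H](O[Si](C)(C)C(C)(C)C)[C@@H](C)C=O | intermediate
8 | tert-butyldimethyl(vinyloxy)silane | C=CO[Si](C)(C)C(C)(C)C | starting material
9 | (3S,4S,5R,6E)-3,5-bis[(tert-butyldimethylsilyl)oxy]-7-iodo-4,6-dimethylhept-6-enal | I/C=C(\C)[C@H](O[Si](C)(C)C(C)(C)C)[C@@H](C)[C@@H](O[Si](C)(C)C(C)(C)C)CC=O | intermediate
10 | (E)-pent-2-enal | CC/C=C/C=O | starting material
11 | methylmalonic acid | CC(C(=O)O)C(=O)O | starting material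
12 | 2-[(E)-1-hydroxypent-2-en-1-yl]-2-methylpropanedioic acid (racemic hydroxy diacid) | CC/C=C/C(O)C(C)(C(=O)O)C(=O)O | intermediate (not isolated)
13 | (2E,4E)-2-methylhepta-2,4-dienoic acid | CC/C=C/C=C(\C)C(=O)O | intermediate
14 | dilithium (3E,5E)-2-methylhepta-1,3,5-triene-1,1-diolate | C/C=C/C=C/C(C)=C([O-])[O-].[Li+].[Li+] | intermediate (not isolated)
15 | (3E,5E)-1,1-bis[(tert-butyldimethylsilyl)oxy]-2-methylhepta-1,3,5-triene | C/C=C/C=C/C(C)=C(O[Si](C)(C)C(C)(C)C)O[Si](C)(C)C(C)(C)C | intermediate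
16 | tert-butyldimethylsilyl (2E,4E,6S,7R,9S,10S,11R,12E)-7,9,11-tris[(tert-butyldimethylsilyl)oxy]-13-iodo-2,6,10,12-tetramethyltrideca-2,4,12-trienoate | I/C=C(\C)[C@H](O[Si](C)(C)C(C)(C)C)[C@@H](C)[C@@H](O[Si](C)(C)C(C)(C)C)C[C@@H](O[Si](C)(C)C(C)(C)C)[C@@H](C)/C=C/C=C(\C)C(=O)O[Si](C)(C)C(C)(C)C | intermediate (not isolated)
17 | (2E,4E,6S,7R,9S,10S,11R,12E)-7,9,11-tris[(tert-butyldimethylsilyl)oxy]-13-iodo-2,6,10,12-tetramethyltrideca-2,4,12-trienoic acid | I/C=C(\C)[C@H](O[Si](C)(C)C(C)(C)C)[C@@H](C)[C@@H](O[Si](C)(C)C(C)(C)C)C[C@@H](O[Si](C)(C)C(C)(C)C)[C@@H](C)/C=C/C=C(\C)C(=O)O | intermediate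
18 | 2-methyl-1,3-oxazole-4-carbaldehyde | Cc1nc(C=O)co1 | starting material
19 | 2-(triphenyl-λ5-phosphanylidene)propanal | CC(C=O)=P(c1ccccc1)(c1ccccc1)c1ccccc1 | starting material
20 | (E)-2-methyl-3-(2-methyl-1,3-oxazol-4-yl)prop-2-enal | O=C/C(C)=C/c1coc(C)n1 | intermediate
21 | 2-(dichloromethyl)-4,4,5,5-tetramethyl-1,3,2-dioxaborolane | ClC(Cl)B1OC(C)(C)C(C)(C)O1 | starting material
22 | 2-methyl-4-[(1E,3E)-2-methyl-4-(4,4,5,5-tetramethyl-1,3,2-dioxaborolan-2-yl)buta-1,3-dien-1-yl]-1,3-oxazole | CC(/C=C/B1OC(C)(C)C(C)(C)O1)=C\c1coc(C)n1 | intermediate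
23 | (2E,4E,6S,7R,9S,10S,11R,12E,14E,16E)-7,9,11-tris[(tert-butyldimethylsilyl)oxy]-2,6,10,12,16-pentamethyl-17-(2-methyl-1,3-oxazol-4-yl)heptadeca-2,4,12,14,16-pentaenoic acid | CC(/C=C/C=C(\C)[C@H](O[Si](C)(C)C(C)(C)C)[C@@H](C)[C@@H](O[Si](C)(C)C(C)(C)C)C[C@@H](O[Si](C)(C)C(C)(C)C)[C@@H](C)/C=C/C=C(\C)C(=O)O)=C\c1coc(C)n1 | intermediate
24 | (2E,4E,6S,7R,9S,10S,11R,12E,14E,16E)-7,9,11-trihydroxy-2,6,10,12,16-pentamethyl-17-(2-methyl-1,3-oxazol-4-yl)heptadeca-2,4,12,14,16-pentaenoic acid | CC(/C=C/C=C(\C)[C@H](O)[C@@H](C)[C@@H](O)C[C@@H](O)[C@@H](C)/C=C/C=C(\C)C(=O)O)=C\c1coc(C)n1 | target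

**Step count**
Total: 12 steps. Longest linear sequence: 7 steps (1, 2, 4, 5, 8, 11, 12).

**Steps most likely to fail**

Step 8 (the proposed new reaction). Possible failures are γ- instead of ε-attack, syn instead of anti at C6/C7, incomplete override of the substrate's 1,3-anti bias, and 5Z contamination in 15. The fallback uses known chemistry, sets out from 9 and comes back at 17. Aldehyde 9 is crotylated with (−)-Ipc2B[(E)-crotyl] (Brown anti-crotylation, Si-face, THF, −78 °C; NaOH/H2O2) to give (3S,4R,6S,7S,8R,9E)-6,8-bis[(tert-butyldimethylsilyl)oxy]-10-iodo-3,7,9-trimethyldeca-1,9-dien-4-ol F5. TBSOTf/2,6-lutidine gives (3S,4R,6S,7S,8R,9E)-4,6,8-tris[(tert-butyldimethylsilyl)oxy]-10-iodo-3,7,9-trimethyldeca-1,9-diene F6. OsO4 (cat.)/NMO then NaIO4 cleaves only the terminal vinyl group (the electron-poor iodoalkene survives) to give (2R,3R,5S,6S,7R,8E)-3,5,7-tris[(tert-butyldimethylsilyl)oxy]-9-iodo-2,6,8-trimethylnon-8-enal F7. Vinylogous Horner–Wadsworth–Emmons reaction with ethyl (E)-4-(diethoxyphosphoryl)-2-methylbut-2-enoate (LiHMDS, THF, −78 → 0 °C) gives ethyl (2E,4E,6S,7R,9S,10S,11R,12E)-7,9,11-tris[(tert-butyldimethylsilyl)oxy]-13-iodo-2,6,10,12-tetramethyltrideca-2,4,12-trienoate F8. LiOH in THF/MeOH/H2O then gives acid 17.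

Step 5. The β-silyloxy, α-branched aldehyde 7 may be too bulky for a confined catalyst, or the product 9 may aldolise again. The fallback sets out from 7 and comes back at 9. Allylation with (−)-Ipc2B(allyl) (Si-face, reagent-controlled, Et2O, −78 °C) gives (4S,5S,6R,7E)-6-[(tert-butyldimethylsilyl)oxy]-8-iodo-5,7-dimethylocta-1,7-dien-4-ol F3. TBSOTf/2,6-lutidine gives (4S,5S,6R,7E)-4,6-bis[(tert-butyldimethylsilyl)oxy]-8-iodo-5,7-dimethylocta-1,7-diene F4. OsO4 (cat.)/NMO then NaIO4 cleaves the terminal alkene to aldehyde 9.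

Step 4. Syn/anti ratio and ee are untested with a β-iodo-α-methyl enal. The fallback sets out from 4 and comes back at 7. A tin(II) triflate/chiral diamine-catalysed syn-selective Mukaiyama aldol of (Z)-1-(ethylsulfanyl)-1-(trimethylsilyloxy)prop-1-ene with 4 (EtCN, −78 °C, slow addition) gives S-ethyl (2R,3R,4E)-3-hydroxy-5-iodo-2,4-dimethylpent-4-enethioate F1. TBSOTf/2,6-lutidine gives S-ethyl (2R,3R,4E)-3-[(tert-butyldimethylsilyl)oxy]-5-iodo-2,4-dimethylpent-4-enethioate F2. DIBAL-H (CH2Cl2, −78 °C) reduces the thioester to aldehyde 7.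

**Further compounds**
F1 | step 4 | S-ethyl (2R,3R,4E)-3-hydroxy-5-iodo-2,4-dimethylpent-4-enethioate | I/C=C(\C)[C@H](O)[C@@H](C)C(=O)SCC
F2 | step 4 | S-ethyl (2R,3R,4E)-3-[(tert-butyldimethylsilyl)oxy]-5-iodo-2,4-dimethylpent-4-enethioate | I/C=C(\C)[C@H](O[Si](C)(C)C(C)(C)C)[C@@H](C)C(=O)SCC
F3 | step 5 | (4S,5S,6R,7E)-6-[(tert-butyldimethylsilyl)oxy]-8-iodo-5,7-dimethylocta-1,7-dien-4-ol | I/C=C(\C)[C@H](O[Si](C)(C)C(C)(C)C)[C@@H](C)[C@@H](O)CC=C
F4 | step 5 | (4S,5S,6R,7E)-4,6-bis[(tert-butyldimethylsilyl)oxy]-8-iodo-5,7-dimethylocta-1,7-diene | I/C=C(\C)[C@H](O[Si](C)(C)C(C)(C)C)[C@@H](C)[C@@H](O[Si](C)(C)C(C)(C)C)CC=C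
F5 | step 8 | (3S,4R,6S,7S,8R,9E)-6,8-bis[(tert-butyldimethylsilyl)oxy]-10-iodo-3,7,9-trimethyldeca-1,9-dien-4-ol | I/C=C(\C)[C@H](O[Si](C)(C)C(C)(C)C)[C@@H](C)[C@@H](O[Si](C)(C)C(C)(C)C)C[C@@H](O)[C@@H](C)C=C
F6 | step 8 | (3S,4R,6S,7S,8R,9E)-4,6,8-tris[(tert-butyldimethylsilyl)oxy]-10-iodo-3,7,9-trimethyldeca-1,9-diene | I/C=C(\C)[C@H](O[Si](C)(C)C(C)(C)C)[C@@H](C)[C@@H](O[Si](C)(C)C(C)(C)C)C[C@@H](O[Si](C)(C)C(C)(C)C)[C@@H](C)C=C
F7 | step 8 | (2R,3R,5S,6S,7R,8E)-3,5,7-tris[(tert-butyldimethylsilyl)oxy]-9-iodo-2,6,8-trimethylnon-8-enal | I/C=C(\C)[C@H](O[Si](C)(C)C(C)(C)C)[C@@H](C)[C@@H](O[Si](C)(C)C(C)(C)C)C[C@@H](O[Si](C)(C)C(C)(C)C)[C@@H](C)C=O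
F8 | step 8 | ethyl (2E,4E,6S,7R,9S,10S,11R,12E)-7,9,11-tris[(tert-butyldimethylsilyl)oxy]-13-iodo-2,6,10,12-tetramethyltrideca-2,4,12-trienoate | I/C=C(\C)[C@H](O[Si](C)(C)C(C)(C)C)[C@@H](C)[C@@H](O[Si](C)(C)C(C)(C)C)C[C@@H](O[Si](C)(C)C(C)(C)C)[C@@H](C)/C=C/C=C(\C)C(=O)OCC
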